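## Analysis of the target

The target (17) is a linear pentamer of oxygenated benzene rings, A–B–C–D–E, joined only by four diaryl ether oxygens and carrying fourteen free phenolic hydroxyls. It has no stereocentre and no ring other than the five arenes; rotation about the ether bonds is taken as free. Ring A is a 2,4,6-trihydroxyphenyl ether, ring E a 3,4,5-trihydroxyphenyl ether, and ring C a 3,5-dihydroxy ring with ether oxygens on C1 and C4, symmetric about its C1–C4 axis. Rings B and D share one pattern: aryloxy groups on C1 and C2, hydroxyls on C3, C4 and C5, one hydrogen on C6. The free pyrogallol and phloroglucinol units are oxidised by air, fastest under base, so the hydroxyls are carried as methyl ethers as far as possible and released last under acidic, oxygen-free conditions. The difficulty is twofold: every ring is electron-rich, which rules out unassisted nucleophilic aromatic substitution, and the ether oxygens on A1, C4, B2 and D2 are each attached to a carbon flanked by two oxygen-bearing carbons. The strategy rests on ring D: its C1 (ether to ring C) is para to the C4 oxygen and next to the lone C6 hydrogen, its C5 oxygen is ortho to the C4 oxygen and its C3 oxygen blocks the other ortho position, so that, if C4 and C5 are read as the carbonyls of an ortho-quinone, C1 is the unsubstituted β-carbon of the C5 carbonyl.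

## Retrosynthetic reasoning

**17 to 16.** The twelve O–CH3 bonds are cut last. Methyl ethers are the only protecting group that survives copper couplings, peracid and hydrogenolysis alike, and Lewis-acid demethylation leaves diaryl ether bonds untouched. The forward reaction has to cleave twelve ethers on a substrate that already holds a free catechol on ring D.

**16 to 13 and 10.** Two bonds on ring D are cut together: the D5–O bond and the bond between D1 and the ring C oxygen. This removes the most crowded ether of the molecule (the ring C oxygen lies between two methoxy groups) and reduces ring D to the guaiacol 13, which has oxygen only on D2, D3 and D4. The forward reaction must oxygenate 13 at D5 with O2 and a copper catalyst, let the hydroxyl of 10 add to D1 of the resulting ortho-quinone 14, and end with a reductive work-up. Cutting here rather than at D2–O keeps the easy ether (hindered oxygen, unhindered ring E carbon) for conventional coupling.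

**13 to 11 and 12.** The bond between the D2 oxygen and E1 is cut. Diol 11 is symmetric, so arylation of either hydroxyl gives the same product, and boronic acid 12 is unhindered. The forward Chan–Lam coupling only has to stop after one arylation.

**10 to 9, then to 6 and 8.** The ring C hydroxyl of 10 is masked as a benzyl ether in 9, to be released by hydrogenolysis without touching methyl ethers. The bond between the B2 oxygen and C1 of ring C is then cut. This polarity places the hindrance on the phenol 6, which copper couplings tolerate, and leaves bromide 8 with two ortho hydrogens.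

**6 to 4, then to 2 and 3.** The B2 oxygen of 6 is traced back to the formyl carbon of 4 by Baeyer–Villiger oxidation. The bond between the ring A oxygen and B1 is then cut to give phenol 3 and bromoaldehyde 2. The formyl group serves twice: it activates the neighbouring C–Br bond for coupling with the hindered phenol 3, and it is the latent B2 oxygen.

**2 to 1, and 8 to 7.** The formyl C–C bond of 2 is cut to give the symmetric bromide 1, whose two free positions are equivalent, so formylation can give only one product. Benzyl ether 8 comes from phenol 7 by O-alkylation.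

## Alternatives that were turned down

**Alternative 1:** Ring C would be built by a Danheiser benzannulation. The disconnection takes ring C apart into the cyclobutenone 3-ethoxy-4-[3,4,5-trimethoxy-2-(3,4,5-trimethoxyphenoxy)phenoxy]cyclobut-2-en-1-one (A2), which already carries rings D and E through an sp3 C–O bond, and (triisopropylsiloxy)acetylene (A3). On heating, A2 opens to a vinylketene, which adds to A3 in a (2+2) cycloaddition. Ring opening and 6π closure then give the phenol 3-ethoxy-2-[3,4,5-trimethoxy-2-(3,4,5-trimethoxyphenoxy)phenoxy]-5-[(triisopropylsilyl)oxy]phenol (A1).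
- For: the reaction class is well established, its regiochemistry follows from the mechanism, and the crowded oxygen on C4 of ring C is attached before ring C is aromatic. On precedent it is stronger than the chosen key step.
- Against: ring C is the symmetric ring of the target, so the three differently protected oxygens of A1 buy nothing, and the same pattern is purchasable as 7. A2 needs several steps from a squaric ester plus a separately made two-ring phenol. After A1 the phenol must be capped, the silyl group removed, and ring C joined to the crowded B2 carbon with the unfavourable polarity (unhindered phenol, hindered electron-rich halide).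
- Comparison: ring D, the ring that is hard to oxygenate, is not addressed, and the route would be roughly twice as long. The chosen strategy offers less precedent but installs the ring D oxygen and the C–D ether in one step from a one-step precursor.

**Alternative 2:** Ring D would be made from a squarate by ring expansion. The disconnection cuts D1–D6. The precursor is 3,4-dimethoxy-4-(1-methoxyethenyl)-2-(3,4,5-trimethoxyphenoxy)cyclobut-2-en-1-one (A5). Heated in toluene, A5 opens to a dienylketene whose ketene carbon bonds to the terminal vinyl carbon, giving 3,4,5-trimethoxy-2-(3,4,5-trimethoxyphenoxy)phenol (A4) with only the D1 hydroxyl free.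
- For: all five ring D oxygens are placed by construction, the thermal step needs no reagent, and its regiochemical certainty on ring D is higher than that of the chosen oxygenation.
- Against: A5 takes three to four steps, including addition of a vinyl-lithium to one of two carbonyls that differ only in a methoxy versus an aryloxy donor. A4 still lacks the bond to ring C, and with D1 as the oxygen partner ring C must be the electrophile at a carbon flanked by two methoxy groups, the worst polarity for this ether. A phenol of this type is also reachable in three conventional steps (formylation, Ullmann coupling, Baeyer–Villiger oxidation), as steps 1 to 3 show for ring B.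
- Comparison: the alternative builds ring D but leaves the hardest inter-ring bond open; the chosen key step forms that bond.

**Alternative 3:** Ring E would be grown last on the tetramer. The D2 phenol of an A–B–C–D tetramer would be converted with trichloroethylene (A9) and an alkyllithium into the ethynyl ether 1-(ethynyloxy)-2,3,4-trimethoxy-6-{2,6-dimethoxy-4-[2,3,4-trimethoxy-6-(2,4,6-trimethoxyphenoxy)phenoxy]phenoxy}benzene (A7); in this sequence A9 supplies both alkyne carbons. The cyclobutenone partner is 4-(benzyloxy)-3-ethoxycyclobut-2-en-1-one (A8). Heating A7 with A8 would form E2–E3 and E1–E6 and close ring E, giving 2-(benzyloxy)-3-ethoxy-5-{2,3,4-trimethoxy-6-{2,6-dimethoxy-4-[2,3,4-trimethoxy-6-(2,4,6-trimethoxyphenoxy)phenoxy]phenoxy}phenoxy}phenol (A6), in which the benzyloxy and ethoxy groups of A8 sit on E4 and E5.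
- For: the hindered D2 oxygen is bonded to a small two-carbon unit, not to an arene, and the annulation is a known reaction class.
- Against: ring E is the simplest ring of the target, symmetric and purchasable as 12 or 1, and the D2–E1 ether is the kind that copper coupling handles (hindered phenol, unhindered aryl partner). The hydroxyl, benzyl and ethyl differentiation in A6 is pointless because all three oxygens end as hydroxyls. The ynol ether sequence needs excess alkyllithium on a tetramer with eleven methoxy groups and several positions prone to ortho-lithiation, and all this falls on the most advanced intermediate.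
- Comparison: the tetramer, with its crowded C–D ether, must still come from elsewhere. The alternative is more linear and longer; the chosen strategy spends its risk on ring D, where the structural problem lies.

Key step: step 8

Assumption: rings are lettered A to E from the 2,4,6-trihydroxyphenoxy end to the 3,4,5-trihydroxyphenyl end; ring D is numbered with C1 at the ether to ring C and C2 at the ether to ring E; compounds 1, 3, 7, 11 and 12 are taken as purchasable.

## Route

**Step 1**
Reactants: 1 5-bromo-1,2,3-trimethoxybenzene
Product: 2 6-bromo-2,3,4-trimethoxybenzaldehyde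
Conditions: Cl2CHOMe, TiCl4, CH2Cl2, 0 °C; then ice-water
Reagents that add atoms: dichloromethyl methyl ether COC(Cl)Cl; water O
Why: Rieche formylation; the two free positions of 1 are equivalent by symmetry and each is ortho and para to a methoxy group, so one aldehyde should form. At 0 °C TiCl4 should leave the methyl ethers intact.

**Step 2**
Reactants: 2 6-bromo-2,3,4-trimethoxybenzaldehyde; 3 2,4,6-trimethoxyphenol
Product: 4 2,3,4-trimethoxy-6-(2,4,6-trimethoxyphenoxy)benzaldehyde
Conditions: CuI (10 mol %), picolinic acid (20 mol %), K3PO4, DMSO, 90 °C, argon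
Reagents that add atoms: none
Why: Ullmann diaryl ether synthesis; the ortho-formyl group activates the C–Br bond and the picolinate-ligated copper catalyst is suited to 2,6-disubstituted phenoxides. The aldehyde has no α-hydrogen and should tolerate K3PO4.

**Step 3**
Reactants: 4 2,3,4-trimethoxy-6-(2,4,6-trimethoxyphenoxy)benzaldehyde
Product: 6 2,3,4-trimethoxy-6-(2,4,6-trimethoxyphenoxy)phenol, via aryl formate 5 (not isolated)
Conditions: mCPBA, CH2Cl2, 0 °C to rt; then K2CO3 (cat.), MeOH, rt
Reagents that add atoms: mCPBA OOC(=O)c1cccc(Cl)c1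
Why: Baeyer–Villiger oxidation; an aryl group with ortho and para oxygen donors migrates in preference to hydrogen, giving the formate, which mild methanolysis cleaves. At 0 °C oxidation of the aldehyde should outpace hydroxylation of the electron-rich rings.

**Step 4**
Reactants: 7 4-bromo-2,6-dimethoxyphenol
Product: 8 2-(benzyloxy)-5-bromo-1,3-dimethoxybenzene
Conditions: BnBr, K2CO3, DMF, rt
Reagents that add atoms: benzyl bromide BrCc1ccccc1
Why: Williamson ether synthesis; the benzyl group masks the ring C hydroxyl, which must be free only in step 8, and can later be removed without touching methyl ethers.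

**Step 5**
Reactants: 6 2,3,4-trimethoxy-6-(2,4,6-trimethoxyphenoxy)phenol; 8 2-(benzyloxy)-5-bromo-1,3-dimethoxybenzene
Product: 9 2-(benzyloxy)-1,3-dimethoxy-5-[2,3,4-trimethoxy-6-(2,4,6-trimethoxyphenoxy)phenoxy]benzene
Conditions: CuI (20 mol %), picolinic acid (40 mol %), K3PO4, DMSO, 100 °C, argon
Reagents that add atoms: none
Why: Ullmann diaryl ether synthesis; the hindrance lies on the phenoxide, which this catalyst tolerates, while the C–Br carbon of 8 has two ortho hydrogens. The inert atmosphere protects the electron-rich phenoxide of 6.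

**Step 6**
Reactants: 9 2-(benzyloxy)-1,3-dimethoxy-5-[2,3,4-trimethoxy-6-(2,4,6-trimethoxyphenoxy)phenoxy]benzene
Product: 10 2,6-dimethoxy-4-[2,3,4-trimethoxy-6-(2,4,6-trimethoxyphenoxy)phenoxy]phenol
Conditions: H2 (1 atm), 10% Pd/C, EtOAc/MeOH, rt
Reagents that add atoms: none
Why: Hydrogenolysis of a benzyl ether; methyl ethers and diaryl ethers are inert and nothing else in 9 is reducible.

**Step 7**
Reactants: 11 2-methoxybenzene-1,3-diol (2-methoxyresorcinol); 12 3,4,5-trimethoxyphenylboronic acid
Product: 13 2-methoxy-3-(3,4,5-trimethoxyphenoxy)phenol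
Conditions: Cu(OAc)2 (1 equiv), pyridine, 4 Å MS, CH2Cl2, air, rt; 11 in threefold excess
Reagents that add atoms: none
Why: Chan–Lam coupling; the two hydroxyls of 11 are equivalent, so mono-arylation gives a single product, and the excess of 11 holds back the second arylation. Air returns the copper to the divalent state.

**Step 8**
Reactants: 13 2-methoxy-3-(3,4,5-trimethoxyphenoxy)phenol; 10 2,6-dimethoxy-4-[2,3,4-trimethoxy-6-(2,4,6-trimethoxyphenoxy)phenoxy]phenol
Product: 16 3-methoxy-5-{2,6-dimethoxy-4-[2,3,4-trimethoxy-6-(2,4,6-trimethoxyphenoxy)phenoxy]phenoxy}-4-(3,4,5-trimethoxyphenoxy)benzene-1,2-diol, via ortho-quinone 14 (not isolated), via aryloxy-ortho-quinone 15 (not isolated)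
Conditions: [Cu(MeCN)4]PF6 (10 mol %), N,N'-di-tert-butylethylenediamine (20 mol %), O2 (1 atm), 4 Å MS, CH2Cl2, rt, 13 (1.5 equiv) added slowly to 10; then aq. Na2S2O4
Reagents that add atoms: dioxygen O=O
Why: Proposed new method: the diamine-bound monovalent copper complex should take up O2 as a dicopper peroxide, bind the phenoxide of 13 and transfer one oxygen atom to D5, its only hydrogen-bearing ortho carbon, giving ortho-quinone 14 in the manner of tyrosinase-type phenol oxygenation. The hydroxyl of 10 should then add in conjugate fashion to D1, the unsubstituted β-carbon of the D5 carbonyl, and enolisation of the adduct gives the catechol. Copper and O2 (or unreacted 14) should reoxidise this catechol to aryloxy-quinone 15, and Na2S2O4 in the work-up returns all quinone to catechol 16. The closest known reaction type is the copper-catalysed aerobic ortho-oxygenation of simple phenols in which a second molecule of the same phenol adds through oxygen to the quinone; new here are two different phenols, a 2,6-dimethoxyphenol as the adding partner and a quinone that already carries two oxygen substituents. No ring is closed and no stereocentre is formed. Site of oxygenation: D3 carries methoxy, so only D5 can be hydroxylated. Site of addition: the D4 carbonyl is deactivated by donation from the D2 aryloxy and D3 methoxy groups, which leaves the D5 enone as the electrophile, and its β-carbon D1 can rearomatise after attack whereas attack at D2 would have to expel ring E as phenoxide. Chemoselectivity between the phenols: 10 has no free ortho or para carbon, so it cannot be oxygenated and can bond only through oxygen, and slow addition of 13 keeps its concentration below that of 10 so that cross-coupling is favoured over self-coupling of 13.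

**Step 9**
Reactants: 16 3-methoxy-5-{2,6-dimethoxy-4-[2,3,4-trimethoxy-6-(2,4,6-trimethoxyphenoxy)phenoxy]phenoxy}-4-(3,4,5-trimethoxyphenoxy)benzene-1,2-diol
Product: 17 5-{2,6-dihydroxy-4-[2,3,4-trihydroxy-6-(2,4,6-trihydroxyphenoxy)phenoxy]phenoxy}-4-(3,4,5-trihydroxyphenoxy)benzene-1,2,3-triol
Conditions: BBr3 (30 equiv), CH2Cl2, −78 °C to rt, argon; then ice-water
Reagents that add atoms: none
Why: Lewis-acid cleavage of aryl methyl ethers; each methoxy oxygen binds boron and bromide removes the methyl group as MeBr. The diaryl ether oxygens have no sp3 carbon to be attacked and should survive; acidic, oxygen-free work-up protects the polyphenol.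

## Compound list

1 | 5-bromo-1,2,3-trimethoxybenzene | COc1cc(Br)cc(OC)c1OC | starting material
2 | 6-bromo-2,3,4-trimethoxybenzaldehyde | COc1cc(Br)c(C=O)c(OC)c1OC | intermediate
3 | 2,4,6-trimethoxyphenol | COc1cc(OC)c(O)c(OC)c1 | starting material
4 | 2,3,4-trimethoxy-6-(2,4,6-trimethoxyphenoxy)benzaldehyde | COc1cc(OC)c(Oc2cc(OC)c(OC)c(OC)c2C=O)c(OC)c1 | intermediate
5 | 2,3,4-trimethoxy-6-(2,4,6-trimethoxyphenoxy)phenyl formate | COc1cc(OC)c(Oc2cc(OC)c(OC)c(OC)c2OC=O)c(OC)c1 | intermediate
6 | 2,3,4-trimethoxy-6-(2,4,6-trimethoxyphenoxy)phenol | COc1cc(OC)c(Oc2cc(OC)c(OC)c(OC)c2O)c(OC)c1 | intermediate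
7 | 4-bromo-2,6-dimethoxyphenol | COc1cc(Br)cc(OC)c1O | starting material
8 | 2-(benzyloxy)-5-bromo-1,3-dimethoxybenzene | COc1cc(Br)cc(OC)c1OCc1ccccc1 | intermediate
9 | 2-(benzyloxy)-1,3-dimethoxy-5-[2,3,4-trimethoxy-6-(2,4,6-trimethoxyphenoxy)phenoxy]benzene | COc1cc(OC)c(Oc2cc(OC)c(OC)c(OC)c2Oc2cc(OC)c(OCc3ccccc3)c(OC)c2)c(OC)c1 | intermediate
10 | 2,6-dimethoxy-4-[2,3,4-trimethoxy-6-(2,4,6-trimethoxyphenoxy)phenoxy]phenol | COc1cc(OC)c(Oc2cc(OC)c(OC)c(OC)c2Oc2cc(OC)c(O)c(OC)c2)c(OC)c1 | intermediate
11 | 2-methoxybenzene-1,3-diol (2-methoxyresorcinol) | COc1c(O)cccc1O | starting material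
12 | 3,4,5-trimethoxyphenylboronic acid | COc1cc(B(O)O)cc(OC)c1OC | starting material
13 | 2-methoxy-3-(3,4,5-trimethoxyphenoxy)phenol | COc1c(O)cccc1Oc1cc(OC)c(OC)c(OC)c1 | intermediate
14 | 3-methoxy-4-(3,4,5-trimethoxyphenoxy)cyclohexa-3,5-diene-1,2-dione | O=C1C(=O)C=CC(Oc2cc(OC)c(OC)c(OC)c2)=C1OC | intermediate
15 | 3-methoxy-5-{2,6-dimethoxy-4-[2,3,4-trimethoxy-6-(2,4,6-trimethoxyphenoxy)phenoxy]phenoxy}-4-(3,4,5-trimethoxyphenoxy)cyclohexa-3,5-diene-1,2-dione | COc1cc(OC)c(Oc2cc(OC)c(OC)c(OC)c2Oc2cc(OC)c(OC3=CC(=O)C(=O)C(OC)=C3Oc3cc(OC)c(OC)c(OC)c3)c(OC)c2)c(OC)c1 | intermediate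
16 | 3-methoxy-5-{2,6-dimethoxy-4-[2,3,4-trimethoxy-6-(2,4,6-trimethoxyphenoxy)phenoxy]phenoxy}-4-(3,4,5-trimethoxyphenoxy)benzene-1,2-diol | COc1cc(OC)c(Oc2cc(OC)c(OC)c(OC)c2Oc2cc(OC)c(Oc3cc(O)c(O)c(OC)c3Oc3cc(OC)c(OC)c(OC)c3)c(OC)c2)c(OC)c1 | intermediate
17 | 5-{2,6-dihydroxy-4-[2,3,4-trihydroxy-6-(2,4,6-trihydroxyphenoxy)phenoxy]phenoxy}-4-(3,4,5-trihydroxyphenoxy)benzene-1,2,3-triol | Oc1cc(O)c(Oc2cc(O)c(O)c(O)c2Oc2cc(O)c(Oc3cc(O)c(O)c(O)c3Oc3cc(O)c(O)c(O)c3)c(O)c2)c(O)c1 | target

## Step count and risk

Total: 9 steps. Longest linear sequence: 7 steps (1, 2, 3, 5, 6, 8, 9); steps 4 and 7 are one-step branches.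

**Step 8 (key step, proposed new method).** Several processes can divert it:
- self-coupling, in which 13 adds to its own quinone 14 (the known pathway);
- one-electron oxidation of the electron-rich phenol 10 at copper, followed by loss of its para aryloxy group;
- ipso substitution at D2 with expulsion of ring E;
- oxygen transfer to the methoxy-bearing D3 with loss of methanol;
- radical coupling of 13 through its free para carbon.

Fallback, known chemistry only, setting out from 10 and 2. Ullmann coupling (CuI, picolinic acid, K3PO4, DMSO) joins the same kind of partners as step 2 and should give 2,3,4-trimethoxy-6-{2,6-dimethoxy-4-[2,3,4-trimethoxy-6-(2,4,6-trimethoxyphenoxy)phenoxy]phenoxy}benzaldehyde (F1). Baeyer–Villiger oxidation of F1 with mCPBA leads to 2,3,4-trimethoxy-6-{2,6-dimethoxy-4-[2,3,4-trimethoxy-6-(2,4,6-trimethoxyphenoxy)phenoxy]phenoxy}phenyl formate (F2), and methanolysis of F2 frees 2,3,4-trimethoxy-6-{2,6-dimethoxy-4-[2,3,4-trimethoxy-6-(2,4,6-trimethoxyphenoxy)phenoxy]phenoxy}phenol (F3). Ullmann coupling of F3 with 1 should give the fully methylated pentamer 1,2,3-trimethoxy-5-{2,3,4-trimethoxy-6-{2,6-dimethoxy-4-[2,3,4-trimethoxy-6-(2,4,6-trimethoxyphenoxy)phenoxy]phenoxy}phenoxy}benzene (F4). BBr3 as in step 9 then converts F4 into 17, where the fallback rejoins the route. It replaces steps 7 and 8.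

**Step 5.** Coupling of the di-ortho-substituted, electron-rich phenoxide of 6 with the unactivated, electron-rich bromide 8 may be slow, so that reductive loss of bromine from 8 or oxidative decay of the phenoxide takes over. Fallback from 8: bromine–lithium exchange (n-BuLi, THF, −78 °C), B(OiPr)3 and acidic work-up should give [4-(benzyloxy)-3,5-dimethoxyphenyl]boronic acid (F5). Chan–Lam coupling of F5 with 6 (Cu(OAc)2, pyridine, 4 Å MS, CH2Cl2, air, rt) forms the same ether at room temperature through transmetalation, not through C–Br activation, and returns to the route at 9.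

**Step 2.** The copper-bound, doubly ortho-substituted phenoxide of 3 may transfer slowly, and 3 is easily oxidised. Fallback from 3: the fluoro analogue of 1, 5-fluoro-1,2,3-trimethoxybenzene (F6), is used in place of the bromide. Rieche formylation of F6 as in step 1 should give 6-fluoro-2,3,4-trimethoxybenzaldehyde (F7). Uncatalysed nucleophilic aromatic substitution on F7, in which the potassium salt of 3 displaces the ortho-formyl-activated fluoride (K2CO3, DMF, 120 °C), then returns to the route at 4.

**Step 7.** Double arylation of 11, and loss of 12 by protodeboronation or oxidation, may erode the statistical mono-arylation. Fallback from 11: mono-benzylation (BnBr, K2CO3, acetone) gives 3-(benzyloxy)-2-methoxyphenol (F8). Ullmann coupling of F8 with 1 (CuI, picolinic acid, K3PO4, DMSO), which can be driven with excess bromide, gives 1-(benzyloxy)-2-methoxy-3-(3,4,5-trimethoxyphenoxy)benzene (F9). Hydrogenolysis of F9 (H2, Pd/C) returns to the route at 13.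

**Step 9.** Demethylation of the most crowded ethers may stay incomplete, and the free polyphenol may oxidise during isolation. Fallback from 16: after BBr3 the crude product is acetylated without isolation (Ac2O, pyridine) to the tetradeca-O-acetyl derivative of 17 (F10). F10 is stable on silica, so incompletely demethylated material can be separated and resubmitted. Acid-catalysed methanolysis of F10 (HCl, degassed MeOH, argon) returns to the route at 17.

## Further compounds

F1 | step 8 | 2,3,4-trimethoxy-6-{2,6-dimethoxy-4-[2,3,4-trimethoxy-6-(2,4,6-trimethoxyphenoxy)phenoxy]phenoxy}benzaldehyde | COc1cc(OC)c(Oc2cc(OC)c(OC)c(OC)c2Oc2cc(OC)c(Oc3cc(OC)c(OC)c(OC)c3C=O)c(OC)c2)c(OC)c1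
F2 | step 8 | 2,3,4-trimethoxy-6-{2,6-dimethoxy-4-[2,3,4-trimethoxy-6-(2,4,6-trimethoxyphenoxy)phenoxy]phenoxy}phenyl formate | COc1cc(OC)c(Oc2cc(OC)c(OC)c(OC)c2Oc2cc(OC)c(Oc3cc(OC)c(OC)c(OC)c3OC=O)c(OC)c2)c(OC)c1
F3 | step 8 | 2,3,4-trimethoxy-6-{2,6-dimethoxy-4-[2,3,4-trimethoxy-6-(2,4,6-trimethoxyphenoxy)phenoxy]phenoxy}phenol | COc1cc(OC)c(Oc2cc(OC)c(OC)c(OC)c2Oc2cc(OC)c(Oc3cc(OC)c(OC)c(OC)c3O)c(OC)c2)c(OC)c1
F4 | step 8 | 1,2,3-trimethoxy-5-{2,3,4-trimethoxy-6-{2,6-dimethoxy-4-[2,3,4-trimethoxy-6-(2,4,6-trimethoxyphenoxy)phenoxy]phenoxy}phenoxy}benzene | COc1cc(OC)c(Oc2cc(OC)c(OC)c(OC)c2Oc2cc(OC)c(Oc3cc(OC)c(OC)c(OC)c3Oc3cc(OC)c(OC)c(OC)c3)c(OC)c2)c(OC)c1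
F5 | step 5 | [4-(benzyloxy)-3,5-dimethoxyphenyl]boronic acid | COc1cc(B(O)O)cc(OC)c1OCc1ccccc1
F6 | step 2 | 5-fluoro-1,2,3-trimethoxybenzene | COc1cc(F)cc(OC)c1OC
F7 | step 2 | 6-fluoro-2,3,4-trimethoxybenzaldehyde | COc1cc(F)c(C=O)c(OC)c1OC
F8 | step 7 | 3-(benzyloxy)-2-methoxyphenol | COc1c(O)cccc1OCc1ccccc1
F9 | step 7 | 1-(benzyloxy)-2-methoxy-3-(3,4,5-trimethoxyphenoxy)benzene | COc1c(OCc2ccccc2)cccc1Oc1cc(OC)c(OC)c(OC)c1
F10 | step 9 | tetradeca-O-acetyl derivative of 17 | CC(=O)Oc1cc(OC(C)=O)c(Oc2cc(OC(C)=O)c(OC(C)=O)c(OC(C)=O)c2Oc2cc(OC(C)=O)c(Oc3cc(OC(C)=O)c(OC(C)=O)c(OC(C)=O)c3Oc3cc(OC(C)=O)c(OC(C)=O)c(OC(C)=O)c3)c(OC(C)=O)c2)c(OC(C)=O)c1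
A1 | alternative 1 | 3-ethoxy-2-[3,4,5-trimethoxy-2-(3,4,5-trimethoxyphenoxy)phenoxy]-5-[(triisopropylsilyl)oxy]phenol | CCOc1cc(O[Si](C(C)C)(C(C)C)C(C)C)cc(O)c1Oc1cc(OC)c(OC)c(OC)c1Oc1cc(OC)c(OC)c(OC)c1
A2 | alternative 1 | 3-ethoxy-4-[3,4,5-trimethoxy-2-(3,4,5-trimethoxyphenoxy)phenoxy]cyclobut-2-en-1-one | CCOC1=CC(=O)C1Oc1cc(OC)c(OC)c(OC)c1Oc1cc(OC)c(OC)c(OC)c1
A3 | alternative 1 | (triisopropylsiloxy)acetylene | C#CO[Si](C(C)C)(C(C)C)C(C)C
A4 | alternative 2 | 3,4,5-trimethoxy-2-(3,4,5-trimethoxyphenoxy)phenol | Oc1cc(OC)c(OC)c(OC)c1Oc1cc(OC)c(OC)c(OC)c1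
A5 | alternative 2 | 3,4-dimethoxy-4-(1-methoxyethenyl)-2-(3,4,5-trimethoxyphenoxy)cyclobut-2-en-1-one | COC(=C)C1(OC)C(OC)=C(Oc2cc(OC)c(OC)c(OC)c2)C1=O
A6 | alternative 3 | 2-(benzyloxy)-3-ethoxy-5-{2,3,4-trimethoxy-6-{2,6-dimethoxy-4-[2,3,4-trimethoxy-6-(2,4,6-trimethoxyphenoxy)phenoxy]phenoxy}phenoxy}phenol | COc1cc(OC)c(Oc2cc(OC)c(OC)c(OC)c2Oc2cc(OC)c(Oc3cc(OC)c(OC)c(OC)c3Oc3cc(O)c(OCc4ccccc4)c(OCC)c3)c(OC)c2)c(OC)c1
A7 | alternative 3 | 1-(ethynyloxy)-2,3,4-trimethoxy-6-{2,6-dimethoxy-4-[2,3,4-trimethoxy-6-(2,4,6-trimethoxyphenoxy)phenoxy]phenoxy}benzene | COc1cc(OC)c(Oc2cc(OC)c(OC)c(OC)c2Oc2cc(OC)c(Oc3cc(OC)c(OC)c(OC)c3OC#C)c(OC)c2)c(OC)c1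
A8 | alternative 3 | 4-(benzyloxy)-3-ethoxycyclobut-2-en-1-one | CCOC1=CC(=O)C1OCc1ccccc1
A9 | alternative 3 | trichloroethylene | ClC=C(Cl)Cl
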